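**Plan**

1. The hardest part is the single sulfate on an outer oxygen (O3') of the 3',4',5'-trioxygenated ring B, next to four other phenols and on an acid-labile ArO–SO3H bond. The flavone skeleton is the easy part and should cost one step.
2. Retrosynthesis: unmask the O3' sulfate (neopentyl diester) and O4'/O5' (diphenylmethylene ketal) last. Then cut ring C at C4a–C4, C4–C3 and O1–C2 in one operation into a ring-A aryl iodide, carbon monoxide (C4) and a ring-B arylacetylene (C3, C2).
3. Enabling feature: C4 is a lone carbonyl carbon between C4a and C3, and C4a lies between two equivalent oxygens of the phloroglucinol ring A (O1 and the 5-OH). Symmetric 2-iodophloroglucinol triacetate therefore needs no regiocontrol and no protecting group that outlives the step.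
4. Ring B is differentiated at the outset: in 3,4,5-trihydroxybenzaldehyde only a vicinal oxygen pair can be tied into a dioxole, which leaves exactly one outer OH for the masked sulfate.
5. Forward order: ring-B alkyne (steps 1–3), ring-A iodide (steps 4–5), three-component closure of ring C (step 6), sulfate unmasking (step 7), ketal hydrogenolysis (step 8).
6. Stereochemistry: the target is achiral (no stereocentre, free rotation about C2–C1'), so nothing has to be set.

Key step: step 6

Remark 1: O3' and O5' are interchanged by rotation about C2–C1', so "3'-sulfate" means the sulfate on either outer oxygen of ring B.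
Remark 2: the target is drawn as the free hydrogen sulfate; it is released from its sodium salt in the last operation, and the salt is the form in which it should be stored.
Remark 3: neopentyl chlorosulfate is taken as a catalogue reagent.

**Route**

Step 1
Reactants: 1 3,4,5-trihydroxybenzaldehyde
Product: 2 7-hydroxy-2,2-diphenyl-1,3-benzodioxole-5-carbaldehyde
Conditions: Ph2CCl2 (1.2 equiv), Ph2O, 175 °C, N2 sweep
Reagents that add atoms: dichlorodiphenylmethane, ClC(Cl)(c1ccccc1)c1ccccc1
Why: Catechol ketalisation with a gem-dichloride (double O-alkylation through the chlorodiphenylmethyl oxocarbenium ion) can only close the five-membered dioxole across a vicinal oxygen pair, and the two vicinal pairs of the symmetric triol are equivalent, so exactly one outer hydroxyl, the future sulfate oxygen, should remain free.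

Step 2
Reactants: 2 7-hydroxy-2,2-diphenyl-1,3-benzodioxole-5-carbaldehyde
Product: 3 6-ethynyl-2,2-diphenyl-1,3-benzodioxol-4-ol
Conditions: Ohira–Bestmann reagent (1.5 equiv), K2CO3 (3 equiv), MeOH, 0 °C to rt; aq. NH4Cl work-up
Reagents that add atoms: dimethyl (1-diazo-2-oxopropyl)phosphonate, COP(=O)(OC)C(=[N+]=[N-])C(C)=O
Why: Seyferth–Gilbert homologation in the Ohira–Bestmann variant (methanolysis of the reagent, olefination of the aldehyde, loss of N2 with 1,2-hydrogen shift) should convert the aldehyde into the terminal alkyne, the phenol being carried as its phenoxide and the ketal being base-stable.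

Step 3
Reactants: 3 6-ethynyl-2,2-diphenyl-1,3-benzodioxol-4-ol
Product: 4 6-ethynyl-2,2-diphenyl-1,3-benzodioxol-4-yl neopentyl sulfate
Conditions: NaHMDS (1.05 equiv), THF, −78 °C; then neopentyl chlorosulfate (1.2 equiv), −78 °C to rt
Reagents that add atoms: neopentyl chlorosulfate, CC(C)(C)COS(=O)(=O)Cl
Why: O-sulfonylation of the sodium phenoxide with an alkyl chlorosulfate (sulfate diester formation) should occur at oxygen only, since one equivalent of base deprotonates the phenol and not the alkyne, and it installs the sulfate as a neutral, acid- and amine-stable neopentyl diester.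

Step 4
Reactants: 5 phloroglucinol (benzene-1,3,5-triol)
Product: 6 2-iodobenzene-1,3,5-triol
Conditions: I2 (1.0 equiv), NaHCO3 (1.1 equiv), THF/H2O (1:1), 0 °C; used crude
Reagents that add atoms: iodine, II
Why: Electrophilic aromatic iodination of a highly activated arene whose three ring CH positions are equivalent should give the mono-iodide under stoichiometric control without any regiochemical question.

Step 5
Reactants: 6 2-iodobenzene-1,3,5-triol
Product: 7 2-iodobenzene-1,3,5-triyl triacetate
Conditions: Ac2O (4 equiv), pyridine, DMAP (cat.), 0 °C to rt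
Reagents that add atoms: acetic anhydride, CC(=O)OC(C)=O
Why: DMAP-catalysed peracetylation should turn the air- and acid-sensitive iodotriol into a stable, less electron-rich aryl iodide whose acetates are removed again by the amine in step 6.

Step 6
Reactants: 7 2-iodobenzene-1,3,5-triyl triacetate; 4 6-ethynyl-2,2-diphenyl-1,3-benzodioxol-4-yl neopentyl sulfate; 8 carbon monoxide
Product: 11 6-(5,7-dihydroxy-4-oxo-4H-chromen-2-yl)-2,2-diphenyl-1,3-benzodioxol-4-yl neopentyl sulfate, via ynone triacetate 9 (not isolated), via enaminone triol 10 (not isolated)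
Conditions: CO (1 atm), PdCl2(PPh3)2 (5 mol %), dppp (5 mol %), thiourea (5 mol %), DBU (0.2 equiv), Et2NH (degassed, solvent), 40 °C; pH 5 buffer work-up
Reagents that add atoms: none
Why: Pd(0) should add to the C–I bond of 7, CO should insert to give the 2,6-diacetoxyaroyl–Pd(II) species, and copper-free, amine-assisted alkynyl transfer from 4 with reductive elimination should forge C4a–C4 and C4–C3 in ynone 9. Diethylamine should then add to C2 of the ynone and aminolyse the three aryl acetates to give β-amino enone 10, whose ortho phenol attacks C2 and expels Et2NH to form O1–C2. The closest known reaction is the Pd-catalysed carbonylative annulation of o-iodophenol acetates with terminal arylacetylenes to flavones (carbonylative Sonogashira coupling followed by oxa-Michael closure). Ring C closes by a 6-endo-trig addition–elimination (formally 6-endo-dig on the ynone), and no stereocentre is formed. The step needs carbonylative rather than direct coupling (the two ortho substituents slow alkynyl transfer relative to CO insertion, and copper is absent) and flavone rather than aurone closure (the secondary-amine relay makes C2 the only electrophilic carbon, and the phenols stay acylated until after C–C coupling). The choice of the cyclising oxygen is immaterial because the two ortho oxygens of ring A are equivalent, the other one becoming the chelated 5-OH and the para one the 7-OH; the neopentyl sulfate and the ketal should be inert to Pd(0), CO and a secondary amine at 40 °C.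

Step 7
Reactants: 11 6-(5,7-dihydroxy-4-oxo-4H-chromen-2-yl)-2,2-diphenyl-1,3-benzodioxol-4-yl neopentyl sulfate
Product: 12 sodium 6-(5,7-dihydroxy-4-oxo-4H-chromen-2-yl)-2,2-diphenyl-1,3-benzodioxol-4-yl sulfate
Conditions: NaN3 (3 equiv), DMF, 70 °C, Ar; reversed-phase purification
Reagents that add atoms: sodium azide, [Na+].[N-]=[N+]=[N-]
Why: SN2 dealkylation of the sulfate diester at the neopentyl carbon by azide, the established unmasking of neopentyl aryl sulfates, should release the aryl sulfate monoanion as leaving group while ketal, phenols and chromone are inert to azide.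

Step 8
Reactants: 12 sodium 6-(5,7-dihydroxy-4-oxo-4H-chromen-2-yl)-2,2-diphenyl-1,3-benzodioxol-4-yl sulfate
Product: 14 tricetin 3'-sulfate (5-(5,7-dihydroxy-4-oxo-4H-chromen-2-yl)-2,3-dihydroxyphenyl hydrogen sulfate), via sodium tricetin 3'-sulfate 13 (not isolated)
Conditions: H2 (1 atm), 10% Pd/C, MeOH/THF/H2O, rt; filter; then 0.1 M HCl (1.0 equiv), 0 °C, C18 desalting, lyophilise
Reagents that add atoms: none
Why: Hydrogenolysis of the doubly benzylic C–O bonds of the diphenylmethylene ketal over Pd/C, which aryl sulfate salts and the flavone enone should survive at 1 atm, frees the 4'- and 5'-hydroxyls, and stoichiometric protonation with reversed-phase desalting should then give the hydrogen sulfate.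

**Compound list**

1 | 3,4,5-trihydroxybenzaldehyde | O=Cc1cc(O)c(O)c(O)c1 | starting material
2 | 7-hydroxy-2,2-diphenyl-1,3-benzodioxole-5-carbaldehyde | O=Cc1cc(O)c2OC(c3ccccc3)(c3ccccc3)Oc2c1 | intermediate
3 | 6-ethynyl-2,2-diphenyl-1,3-benzodioxol-4-ol | C#Cc1cc(O)c2OC(c3ccccc3)(c3ccccc3)Oc2c1 | intermediate
4 | 6-ethynyl-2,2-diphenyl-1,3-benzodioxol-4-yl neopentyl (2,2-dimethylpropyl) sulfate | C#Cc1cc(OS(=O)(=O)OCC(C)(C)C)c2OC(c3ccccc3)(c3ccccc3)Oc2c1 | intermediate
5 | phloroglucinol (benzene-1,3,5-triol) | Oc1cc(O)cc(O)c1 | starting material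
6 | 2-iodobenzene-1,3,5-triol | Oc1cc(O)c(I)c(O)c1 | intermediate
7 | 2-iodobenzene-1,3,5-triyl triacetate | CC(=O)Oc1cc(OC(C)=O)c(I)c(OC(C)=O)c1 | intermediate
8 | carbon monoxide | [C-]#[O+] | starting material
9 | 2-{3-[7-{[(2,2-dimethylpropoxy)sulfonyl]oxy}-2,2-diphenyl-1,3-benzodioxol-5-yl]prop-2-ynoyl}benzene-1,3,5-triyl triacetate (ynone triacetate, formed in the flask) | CC(=O)Oc1cc(OC(C)=O)c(C(=O)C#Cc2cc(OS(=O)(=O)OCC(C)(C)C)c3OC(c4ccccc4)(c4ccccc4)Oc3c2)c(OC(C)=O)c1 | intermediate
10 | 6-[1-(diethylamino)-3-oxo-3-(2,4,6-trihydroxyphenyl)prop-1-en-1-yl]-2,2-diphenyl-1,3-benzodioxol-4-yl neopentyl sulfate (enaminone triol, formed in the flask; push-pull C=C, geometry not fixed, both isomers converge) | CCN(CC)C(=CC(=O)c1c(O)cc(O)cc1O)c1cc(OS(=O)(=O)OCC(C)(C)C)c2OC(c3ccccc3)(c3ccccc3)Oc2c1 | intermediate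
11 | 6-(5,7-dihydroxy-4-oxo-4H-chromen-2-yl)-2,2-diphenyl-1,3-benzodioxol-4-yl neopentyl sulfate | O=c1cc(-c2cc(OS(=O)(=O)OCC(C)(C)C)c3OC(c4ccccc4)(c4ccccc4)Oc3c2)oc2cc(O)cc(O)c12 | intermediate
12 | sodium 6-(5,7-dihydroxy-4-oxo-4H-chromen-2-yl)-2,2-diphenyl-1,3-benzodioxol-4-yl sulfate | O=c1cc(-c2cc(OS(=O)(=O)[O-])c3OC(c4ccccc4)(c4ccccc4)Oc3c2)oc2cc(O)cc(O)c12.[Na+] | intermediate
13 | sodium 5-(5,7-dihydroxy-4-oxo-4H-chromen-2-yl)-2,3-dihydroxyphenyl sulfate (sodium tricetin 3'-sulfate, formed in the flask) | O=c1cc(-c2cc(O)c(O)c(OS(=O)(=O)[O-])c2)oc2cc(O)cc(O)c12.[Na+] | intermediate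
14 | tricetin 3'-sulfate (5-(5,7-dihydroxy-4-oxo-4H-chromen-2-yl)-2,3-dihydroxyphenyl hydrogen sulfate) | O=c1cc(-c2cc(O)c(O)c(OS(=O)(=O)O)c2)oc2cc(O)cc(O)c12 | target

**Step count and risks**

Total step count: 8. Longest linear sequence: 6 steps (1, 2, 3, 6, 7, 8); steps 4 and 5 form the second branch.

Steps most likely to fail:

Step 6. What may go wrong: direct, non-carbonylative coupling followed by 5-endo closure to a 2-arylbenzofuran; capture of the aroyl–palladium species by diethylamine (aminocarbonylation); de-acetylation ahead of oxidative addition, followed by protodeiodination of the electron-rich ring; 5-exo closure to the aurone; or slow erosion of the sulfate diester by the amine. Fallback: the fallback sets out from 4 and comes back to the route at 9. Commercial 2,4,6-trihydroxybenzoic acid would be peracetylated (Ac2O, pyridine, 0 °C) to 2,4,6-tris(acetyloxy)benzoic acid F1 and converted with oxalyl chloride and catalytic DMF in CH2Cl2 into 2,4,6-tris(acetyloxy)benzoyl chloride F2. F2 would be joined to alkyne 4 by a copper-co-catalysed acyl Sonogashira coupling (PdCl2(PPh3)2, CuI, Et3N, THF, rt), which should give ynone triacetate 9 as an isolated compound. Brief treatment of 9 with Et2NH in MeOH (rt to 40 °C) should then lead through 10 to 11. This takes CO uptake and palladium out of the ring closure and uses only two-component chemistry.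

Step 7. What may go wrong: slow substitution at the hindered neopentyl carbon, with competing attack at sulfur and loss of the whole sulfate ester. Fallback: the fallback sets out from 3 and 7 and comes back at 13; it drops the masked sulfate and sulfates late, relying on the acidity order 7-OH > 3'-OH > chelated 5-OH. Alkyne 3 (free phenol), 7 and 8 would be combined under the conditions of step 6. This should pass through 2-[3-(7-hydroxy-2,2-diphenyl-1,3-benzodioxol-5-yl)prop-2-ynoyl]benzene-1,3,5-triyl triacetate F3 and 3-(diethylamino)-3-(7-hydroxy-2,2-diphenyl-1,3-benzodioxol-5-yl)-1-(2,4,6-trihydroxyphenyl)prop-2-en-1-one F4 to 5,7-dihydroxy-2-(7-hydroxy-2,2-diphenyl-1,3-benzodioxol-5-yl)-4H-chromen-4-one F5. Benzyl bromide (1.05 equiv) with KHCO3 in DMF at rt should alkylate only the most acidic 7-OH to give 7-(benzyloxy)-5-hydroxy-2-(7-hydroxy-2,2-diphenyl-1,3-benzodioxol-5-yl)-4H-chromen-4-one F6. Sulfur trioxide–pyridine in pyridine, then aqueous NaHCO3, should sulfate the only unchelated phenol to give sodium 6-[7-(benzyloxy)-5-hydroxy-4-oxo-4H-chromen-2-yl]-2,2-diphenyl-1,3-benzodioxol-4-yl sulfate F7. Hydrogenolysis (H2, Pd/C) of the benzyl ether and the ketal should give 13, which is protonated to 14 as in step 8.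

Step 8. What may go wrong: conjugate reduction of the C2=C3 bond during a sluggish ketal hydrogenolysis, or incomplete cleavage of the ketal on the polar salt. Fallback: the fallback sets out from 11 and comes back at 13; it removes the ketal by acidolysis while the sulfate is still the neutral diester, so no hydrogenation is needed. Heating 11 in AcOH/H2O (4:1, 100 °C) should hydrolyse the diphenylmethylene ketal to 5-(5,7-dihydroxy-4-oxo-4H-chromen-2-yl)-2,3-dihydroxyphenyl neopentyl sulfate F8. Treatment with NaN3 in degassed DMSO at 70 °C under argon should dealkylate F8 to 13, which is protonated to 14 as in step 8.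

**Further compounds**

F1 | step 6 | 2,4,6-tris(acetyloxy)benzoic acid | CC(=O)Oc1cc(OC(C)=O)c(C(=O)O)c(OC(C)=O)c1
F2 | step 6 | 2,4,6-tris(acetyloxy)benzoyl chloride | CC(=O)Oc1cc(OC(C)=O)c(C(=O)Cl)c(OC(C)=O)c1
F3 | step 7 | 2-[3-(7-hydroxy-2,2-diphenyl-1,3-benzodioxol-5-yl)prop-2-ynoyl]benzene-1,3,5-triyl triacetate | CC(=O)Oc1cc(OC(C)=O)c(C(=O)C#Cc2cc(O)c3OC(c4ccccc4)(c4ccccc4)Oc3c2)c(OC(C)=O)c1
F4 | step 7 | 3-(diethylamino)-3-(7-hydroxy-2,2-diphenyl-1,3-benzodioxol-5-yl)-1-(2,4,6-trihydroxyphenyl)prop-2-en-1-one | CCN(CC)C(=CC(=O)c1c(O)cc(O)cc1O)c1cc(O)c2OC(c3ccccc3)(c3ccccc3)Oc2c1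
F5 | step 7 | 5,7-dihydroxy-2-(7-hydroxy-2,2-diphenyl-1,3-benzodioxol-5-yl)-4H-chromen-4-one | O=c1cc(-c2cc(O)c3OC(c4ccccc4)(c4ccccc4)Oc3c2)oc2cc(O)cc(O)c12
F6 | step 7 | 7-(benzyloxy)-5-hydroxy-2-(7-hydroxy-2,2-diphenyl-1,3-benzodioxol-5-yl)-4H-chromen-4-one | O=c1cc(-c2cc(O)c3OC(c4ccccc4)(c4ccccc4)Oc3c2)oc2cc(OCc3ccccc3)cc(O)c12
F7 | step 7 | sodium 6-[7-(benzyloxy)-5-hydroxy-4-oxo-4H-chromen-2-yl]-2,2-diphenyl-1,3-benzodioxol-4-yl sulfate | O=c1cc(-c2cc(OS(=O)(=O)[O-])c3OC(c4ccccc4)(c4ccccc4)Oc3c2)oc2cc(OCc3ccccc3)cc(O)c12.[Na+]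
F8 | step 8 | 5-(5,7-dihydroxy-4-oxo-4H-chromen-2-yl)-2,3-dihydroxyphenyl neopentyl sulfate | O=c1cc(-c2cc(O)c(O)c(OS(=O)(=O)OCC(C)(C)C)c2)oc2cc(O)cc(O)c12
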